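Ring atoms are numbered C1–C10: C1/C10 and C4/C5 are the oxiranes (methyl on C10 and C4), C6 carries the cinnamate, C7 the isopropyl, C8 the hydroxyl. Enabling feature: both oxiranes are cis-fused to the ten-membered ring (C2 and C9 cis on C1–C10, C3 and C6 cis on C4–C5), so the ring is a masked (Z,Z)-cyclodeca-1,5-diene and C1 is the CH end of a Z-trisubstituted alkene next to an unactivated CH2 (C2).
Retrosynthetic cuts, in order: C1–O/C10–O (oxirane from the Z-alkene); ring bond C1–C2 (Z-alkenyl iodide plus primary alkyl iodide); C8–H and the ester C–O (Evans–Tishchenko reduction with cinnamaldehyde); C4–O/C5–O (oxirane); C8–C9 (acylation of an allylic sulfone); C6–C7 (aldol).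
Forward: a Z-enal (C2–C6) and an N-isovaleryl oxazolidinone (C7, C8) are joined by aldol reaction, a Z-iodoallyl sulfone (C9, C10, C1) is attached at C8, the C4–C5 oxirane is made first, the ten-membered ring is then closed at C1–C2, and the C1–C10 oxirane is made last.
Stereochemistry: only C6 and C7 come from a bought auxiliary; the C6 hydroxyl then directs the C4/C5 epoxidation and the hydride to C8, and the C8 hydroxyl directs the C1/C10 epoxidation; both Z geometries come from stereospecific carbometalations of alkynes.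

Key step: step 16

Assumption: the SMILES is taken as drawn, which places the two ring carbons cis on each oxirane (oxiranes derived from Z-alkenes); the four starting materials named in steps 1, 5, 8 and 13 are taken as purchasable.

Step 1
Reactants: 1 tert-butyl(but-3-yn-1-yloxy)dimethylsilane
Product: 3 methyl 5-[(tert-butyldimethylsilyl)oxy]pent-2-ynoate, via lithium acetylide 2 (not isolated)
Conditions: n-BuLi, THF, −78 °C; then ClCO2Me, −78 to 0 °C
Reagents that add atoms: methyl chloroformate, COC(=O)Cl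
Why: Deprotonation of the terminal alkyne and C-acylation of the acetylide by a chloroformate is a standard route to 2-ynoates, and no stereocentre is formed.

Step 2
Reactants: 3 methyl 5-[(tert-butyldimethylsilyl)oxy]pent-2-ynoate
Product: 5 methyl (2Z)-5-[(tert-butyldimethylsilyl)oxy]-3-methylpent-2-enoate, via alkenylcuprate adduct 4 (not isolated)
Conditions: Me2CuLi, THF, −78 °C; aq. NH4Cl quench at −78 °C
Reagents that add atoms: lithium dimethylcuprate, [Li+].C[Cu-]C
Why: syn-Carbocupration of the ynoate (cuprate conjugate addition) followed by protonation with retention at −78 °C, before the adduct can equilibrate through the allenolate, puts the new methyl cis to H, so the CH2CH2OSi chain ends cis to the ester (Z).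

Step 3
Reactants: 5 methyl (2Z)-5-[(tert-butyldimethylsilyl)oxy]-3-methylpent-2-enoate
Product: 6 (2Z)-5-[(tert-butyldimethylsilyl)oxy]-3-methylpent-2-en-1-ol
Conditions: i-Bu2AlH (2.2 equiv), CH2Cl2, −78 °C; aq. potassium sodium tartrate
Reagents that add atoms: none
Why: 1,2-Reduction of an enoate by i-Bu2AlH at low temperature is standard and should leave the Z geometry and the silyl ether untouched.

Step 4
Reactants: 6 (2Z)-5-[(tert-butyldimethylsilyl)oxy]-3-methylpent-2-en-1-ol
Product: 7 (2Z)-5-[(tert-butyldimethylsilyl)oxy]-3-methylpent-2-enal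
Conditions: TEMPO (10 mol%), PhI(OAc)2, CH2Cl2, 0 °C; used at once
Reagents that add atoms: none
Why: Oxoammonium oxidation (TEMPO with PhI(OAc)2) of an allylic alcohol is non-basic, and the same conditions are known to turn nerol into neral without Z/E isomerisation.

Step 5
Reactants: 8 prop-2-yn-1-ol
Product: 10 (2Z)-3-iodo-2-methylprop-2-en-1-ol, via alkenylmagnesium chelate 9 (not isolated)
Conditions: MeMgBr (2.5 equiv), CuI (10 mol%), THF, −10 °C to rt; then iodine, −10 °C
Reagents that add atoms: methylmagnesium bromide, C[Mg]Br; iodine, [I][I]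
Why: Copper-catalysed anti-carbomagnesiation of the propargylic magnesium alkoxide gives a five-membered oxa-magnesacycle, so iodinolysis with retention leaves iodine cis to CH2OH (Z).

Step 6
Reactants: 10 (2Z)-3-iodo-2-methylprop-2-en-1-ol
Product: 11 (1Z)-3-bromo-1-iodo-2-methylprop-1-ene
Conditions: CBr4, PPh3, CH2Cl2, 0 °C
Reagents that add atoms: carbon tetrabromide, BrC(Br)(Br)Br
Why: Appel bromination of the primary allylic alcohol is an SN2 displacement of the oxyphosphonium group and does not touch the alkenyl iodide or its geometry.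

Step 7
Reactants: 11 (1Z)-3-bromo-1-iodo-2-methylprop-1-ene
Product: 12 {[(2Z)-3-iodo-2-methylprop-2-en-1-yl]sulfonyl}benzene
Conditions: PhSO2Na, DMF, rt
Reagents that add atoms: sodium benzenesulfinate, [Na+].[O-]S(=O)c1ccccc1
Why: S-Alkylation of a sulfinate by a primary allylic bromide (SN2) is a standard sulfone synthesis.

Step 8
Reactants: 13 (4S)-4-benzyl-3-(3-methylbutanoyl)oxazolidin-2-one; 7 (2Z)-5-[(tert-butyldimethylsilyl)oxy]-3-methylpent-2-enal
Product: 15 (4S)-4-benzyl-3-[(2S,3R,4Z)-7-[(tert-butyldimethylsilyl)oxy]-3-hydroxy-5-methyl-2-(propan-2-yl)hept-4-enoyl]oxazolidin-2-one, via dibutylboron enolate 14 (not isolated)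
Conditions: Bu2BOTf, i-Pr2NEt, CH2Cl2, 0 °C; then 7, −78 to 0 °C; H2O2, pH 7 buffer, MeOH
Reagents that add atoms: none
Why: Evans syn-aldol reaction, in which the Z-boron enolate reacts through a Zimmerman–Traxler chair on the face away from the benzyl group and sets C7 and C6 syn (2S,3R in the acyl chain), the only stereocentres taken from a bought chiral source.

Step 9
Reactants: 15 (4S)-4-benzyl-3-[(2S,3R,4Z)-7-[(tert-butyldimethylsilyl)oxy]-3-hydroxy-5-methyl-2-(propan-2-yl)hept-4-enoyl]oxazolidin-2-one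
Product: 16 (2S,3R,4Z)-7-[(tert-butyldimethylsilyl)oxy]-3-hydroxy-N-methoxy-N,5-dimethyl-2-(propan-2-yl)hept-4-enamide
Conditions: MeNH(OMe)·HCl, AlMe3, CH2Cl2, −10 to 0 °C
Reagents that add atoms: N,O-dimethylhydroxylamine hydrochloride, CNOC.Cl
Why: Aluminium amide transamination of a β-hydroxy N-acyloxazolidinone, helped by the C6 aluminium alkoxide, is the standard auxiliary removal to a Weinreb amide and should not epimerise C7.

Step 10
Reactants: 12 {[(2Z)-3-iodo-2-methylprop-2-en-1-yl]sulfonyl}benzene; 16 (2S,3R,4Z)-7-[(tert-butyldimethylsilyl)oxy]-3-hydroxy-N-methoxy-N,5-dimethyl-2-(propan-2-yl)hept-4-enamide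
Product: 18 (1Z,5S,6R,7Z)-10-[(tert-butyldimethylsilyl)oxy]-6-hydroxy-1-iodo-2,8-dimethyl-3-(phenylsulfonyl)-5-(propan-2-yl)deca-1,7-dien-4-one (mixture of C3 epimers), via lithiated sulfone 17 (not isolated)
Conditions: 12 (3.0 equiv), LiN(SiMe3)2 (2.9 equiv), THF, −78 °C; then 16, −78 to −20 °C; AcOH
Reagents that add atoms: none
Why: C-Acylation of an α-sulfonyl carbanion by a Weinreb amide stops at the ketone stage through the chelated tetrahedral adduct; the allylic sulfone anion reacts at its α-carbon, the silylamide base avoids iodine–lithium exchange, and the extra anion covers the free hydroxyl.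

Step 11
Reactants: 18 (1Z,5S,6R,7Z)-10-[(tert-butyldimethylsilyl)oxy]-6-hydroxy-1-iodo-2,8-dimethyl-3-(phenylsulfonyl)-5-(propan-2-yl)deca-1,7-dien-4-one
Product: 19 (1Z,5S,6R,7Z)-10-[(tert-butyldimethylsilyl)oxy]-6-hydroxy-1-iodo-2,8-dimethyl-5-(propan-2-yl)deca-1,7-dien-4-one
Conditions: SmI2 (2.5 equiv), THF/MeOH, −78 °C
Reagents that add atoms: none
Why: Reductive desulfonylation of a β-keto sulfone by SmI2 is fast at −78 °C, where alkenyl iodides are not reduced, and protonation at C9 by MeOH keeps the Z-iodoalkene out of conjugation.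

Step 12
Reactants: 19 (1Z,5S,6R,7Z)-10-[(tert-butyldimethylsilyl)oxy]-6-hydroxy-1-iodo-2,8-dimethyl-5-(propan-2-yl)deca-1,7-dien-4-one
Product: 20 (1Z,5S,6S,7R,8S)-10-[(tert-butyldimethylsilyl)oxy]-7,8-epoxy-6-hydroxy-1-iodo-2,8-dimethyl-5-(propan-2-yl)dec-1-en-4-one
Conditions: mCPBA, NaHCO3, CH2Cl2, 0 °C
Reagents that add atoms: 3-chloroperoxybenzoic acid, OOC(=O)c1cccc(Cl)c1
Why: Hydroxyl-directed peracid epoxidation of a Z-allylic alcohol, in which allylic 1,3-strain with the cis CH2 (C3) holds the C6–H in the alkene plane and the hydrogen-bonded peracid delivers oxygen syn to the C6 hydroxyl (threo), sets C5 and C4 in one event while the electron-poor iodoalkene should not react.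

Step 13
Reactants: 20 (1Z,5S,6S,7R,8S)-10-[(tert-butyldimethylsilyl)oxy]-7,8-epoxy-6-hydroxy-1-iodo-2,8-dimethyl-5-(propan-2-yl)dec-1-en-4-one; 21 (2E)-3-phenylprop-2-enal (cinnamaldehyde)
Product: 23 (1Z,4R,5R,6S,7R,8S)-10-[(tert-butyldimethylsilyl)oxy]-7,8-epoxy-4-hydroxy-1-iodo-2,8-dimethyl-5-(propan-2-yl)dec-1-en-6-yl (2E)-3-phenylprop-2-enoate, via C6 hemiacetal 22 (not isolated)
Conditions: SmI2 (30 mol%, premixed with 21), 21 (5 equiv), THF, −10 °C
Reagents that add atoms: none
Why: Evans–Tishchenko reduction, in which the samarium-bound hemiacetal of the C6 hydroxyl and cinnamaldehyde passes its hydride to the C8 ketone through a six-membered chair, should give the 1,3-anti C8 carbinol and leave the oxidised aldehyde as the C6 cinnamate in the same event.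

Step 14
Reactants: 23 (1Z,4R,5R,6S,7R,8S)-10-[(tert-butyldimethylsilyl)oxy]-7,8-epoxy-4-hydroxy-1-iodo-2,8-dimethyl-5-(propan-2-yl)dec-1-en-6-yl (2E)-3-phenylprop-2-enoate
Product: 24 (1Z,4R,5R,6S,7R,8S)-7,8-epoxy-4,10-dihydroxy-1-iodo-2,8-dimethyl-5-(propan-2-yl)dec-1-en-6-yl (2E)-3-phenylprop-2-enoate
Conditions: HF·pyridine, pyridine, THF, 0 °C
Reagents that add atoms: none
Why: Buffered HF·pyridine cleaves the primary silyl ether under non-basic conditions, so neither 1,3-acyl migration of the cinnamate nor oxirane opening is expected.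

Step 15
Reactants: 24 (1Z,4R,5R,6S,7R,8S)-7,8-epoxy-4,10-dihydroxy-1-iodo-2,8-dimethyl-5-(propan-2-yl)dec-1-en-6-yl (2E)-3-phenylprop-2-enoate
Product: 25 (1Z,4R,5R,6S,7R,8S)-7,8-epoxy-4-hydroxy-1,10-diiodo-2,8-dimethyl-5-(propan-2-yl)dec-1-en-6-yl (2E)-3-phenylprop-2-enoate
Conditions: iodine, PPh3, imidazole, CH2Cl2, 0 °C
Reagents that add atoms: iodine, [I][I]
Why: Appel-type iodination is selective for the unhindered primary alcohol over the hindered secondary C8 hydroxyl, and the imidazole buffer should keep the oxirane intact.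

Step 16
Reactants: 25 (1Z,4R,5R,6S,7R,8S)-7,8-epoxy-4-hydroxy-1,10-diiodo-2,8-dimethyl-5-(propan-2-yl)dec-1-en-6-yl (2E)-3-phenylprop-2-enoate
Product: 26 (1(10)Z,4S,5R,6S,7R,8R)-4,5-epoxy-8-hydroxygermacr-1(10)-en-6-yl (2E)-3-phenylprop-2-enoate
Conditions: NiBr2(dme) (30 mol%), 4,4'-di-tert-butyl-2,2'-bipyridine (33 mol%), TDAE (2.5 equiv), MeCN, 40 °C; 25 added by syringe pump (final 2 mM)
Reagents that add atoms: none
Why: Proposed new method: a nickel-catalysed reductive cross-electrophile coupling run intramolecularly, in which bipyridine-ligated low-valent nickel (kept reduced by the organic reductant TDAE) inserts by a two-electron path into the C1–I bond of the Z-alkenyl iodide with retention, a low-valent nickel centre abstracts iodine from the primary C2–I bond to give the C2 radical, and capture of this radical by the tethered alkenylnickel followed by C(sp2)–C(sp3) reductive elimination from trivalent nickel forms C1–C2; the closest known reaction type is the intermolecular nickel-catalysed cross-electrophile coupling of alkenyl halides with primary alkyl halides, which keeps alkene geometry, and the new element is its use to close a medium carbocycle. The ten-membered ring is closed by reductive elimination from an eleven-membered nickelacycle, with C1 staying in the ring as part of the endocyclic C1=C10 double bond. No stereocentre is created, and the Z geometry of C1=C10 is carried over from the alkenyl iodide. The step needs ring closure to beat oligomerisation and needs the two C–I bonds to be activated by different mechanisms; the first is served by the two cis turn elements (the Z-iodoalkene and the cis-fused C4–C5 oxirane, which hold C1 and C2 on the same side of the chain), by the three substituted carbons C6–C8 and by slow addition, the second by the sp2 versus sp3 nature of the two iodides. TDAE leaves no Lewis-acidic metal salt, so the trisubstituted oxirane, the cinnamate and the free C8 hydroxyl should survive, and the C2 radical has no alkene or oxirane placed for a fast rearrangement.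

Step 17
Reactants: 26 (1(10)Z,4S,5R,6S,7R,8R)-4,5-epoxy-8-hydroxygermacr-1(10)-en-6-yl (2E)-3-phenylprop-2-enoate
Product: 27 (1R,4S,5R,6S,7R,8R,10S)-1,10:4,5-diepoxy-8-hydroxygermacran-6-yl (2E)-3-phenylprop-2-enoate (target)
Conditions: VO(acac)2 (10 mol%), t-BuOOH (1.5 equiv, in decane), CH2Cl2, 0 °C to rt
Reagents that add atoms: tert-butyl hydroperoxide, CC(C)(C)OO
Why: Vanadium-catalysed hydroxyl-directed epoxidation of a homoallylic alcohol, in which the C8 vanadate ester delivers the peroxide oxygen to C1=C10 through a chair-like six-membered array (V, O, C8, C9, C10, O) with C7 and C1 equatorial, should give the oxirane 1,3-syn to the C8 hydroxyl (C10 S, C1 R) with the cis fusion fixed by the Z-alkene, while the electron-poor cinnamate alkene has no directing group.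

Compound list
1 | tert-butyl(but-3-yn-1-yloxy)dimethylsilane | C#CCCO[Si](C)(C)C(C)(C)C | starting material
2 | lithium acetylide of 1 | [Li]C#CCCO[Si](C)(C)C(C)(C)C | intermediate (not isolated)
3 | methyl 5-[(tert-butyldimethylsilyl)oxy]pent-2-ynoate | COC(=O)C#CCCO[Si](C)(C)C(C)(C)C | intermediate
4 | lithium alkenyl(methyl)cuprate from syn addition to 3 (Cu on C2 cis to the new C3 methyl) | COC(=O)/C([Cu-]C)=C(/C)CCO[Si](C)(C)C(C)(C)C.[Li+] | intermediate (not isolated)
5 | methyl (2Z)-5-[(tert-butyldimethylsilyl)oxy]-3-methylpent-2-enoate | COC(=O)/C=C(/C)CCO[Si](C)(C)C(C)(C)C | intermediate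
6 | (2Z)-5-[(tert-butyldimethylsilyl)oxy]-3-methylpent-2-en-1-ol | OC/C=C(/C)CCO[Si](C)(C)C(C)(C)C | intermediate
7 | (2Z)-5-[(tert-butyldimethylsilyl)oxy]-3-methylpent-2-enal | O=C/C=C(/C)CCO[Si](C)(C)C(C)(C)C | intermediate
8 | prop-2-yn-1-ol | C#CCO | starting material
9 | (Z)-alkenylmagnesium bromide chelated to its magnesium alkoxide (Mg cis to CH2O) | C/C(CO[Mg]Br)=C/[Mg]Br | intermediate (not isolated)
10 | (2Z)-3-iodo-2-methylprop-2-en-1-ol | OC/C(C)=C\I | intermediate
11 | (1Z)-3-bromo-1-iodo-2-methylprop-1-ene | BrC/C(C)=C\I | intermediate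
12 | {[(2Z)-3-iodo-2-methylprop-2-en-1-yl]sulfonyl}benzene | O=S(=O)(C/C(C)=C\I)c1ccccc1 | intermediate
13 | (4S)-4-benzyl-3-(3-methylbutanoyl)oxazolidin-2-one | CC(C)CC(=O)N1[C@@H](Cc2ccccc2)COC1=O | starting material
14 | dibutylboron (Z)-enolate of 13 | CC(C)/C=C(\OB(CCCC)CCCC)N1[C@@H](Cc2ccccc2)COC1=O | intermediate (not isolated)
15 | (4S)-4-benzyl-3-[(2S,3R,4Z)-7-[(tert-butyldimethylsilyl)oxy]-3-hydroxy-5-methyl-2-(propan-2-yl)hept-4-enoyl]oxazolidin-2-one | CC(C)[C@@H]([C@H](O)/C=C(C)\CCO[Si](C)(C)C(C)(C)C)C(=O)N1[C@@H](Cc2ccccc2)COC1=O | intermediate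
16 | (2S,3R,4Z)-7-[(tert-butyldimethylsilyl)oxy]-3-hydroxy-N-methoxy-N,5-dimethyl-2-(propan-2-yl)hept-4-enamide | CC(C)[C@@H]([C@H](O)/C=C(C)\CCO[Si](C)(C)C(C)(C)C)C(=O)N(C)OC | intermediate
17 | α-lithio derivative of sulfone 12 | [Li]C(/C(C)=C\I)S(=O)(=O)c1ccccc1 | intermediate (not isolated)
18 | (1Z,5S,6R,7Z)-10-[(tert-butyldimethylsilyl)oxy]-6-hydroxy-1-iodo-2,8-dimethyl-3-(phenylsulfonyl)-5-(propan-2-yl)deca-1,7-dien-4-one, mixture of C3 epimers | CC(C)[C@@H]([C@H](O)/C=C(C)\CCO[Si](C)(C)C(C)(C)C)C(=O)C(/C(C)=C\I)S(=O)(=O)c1ccccc1 | intermediate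
19 | (1Z,5S,6R,7Z)-10-[(tert-butyldimethylsilyl)oxy]-6-hydroxy-1-iodo-2,8-dimethyl-5-(propan-2-yl)deca-1,7-dien-4-one | CC(C)[C@@H]([C@H](O)/C=C(C)\CCO[Si](C)(C)C(C)(C)C)C(=O)C/C(C)=C\I | intermediate
20 | (1Z,5S,6S,7R,8S)-10-[(tert-butyldimethylsilyl)oxy]-7,8-epoxy-6-hydroxy-1-iodo-2,8-dimethyl-5-(propan-2-yl)dec-1-en-4-one | CC(C)[C@@H]([C@H](O)[C@H]1O[C@@]1(C)CCO[Si](C)(C)C(C)(C)C)C(=O)C/C(C)=C\I | intermediate
21 | (2E)-3-phenylprop-2-enal (cinnamaldehyde) | O=C/C=C/c1ccccc1 | starting material
22 | hemiacetal of the C6 hydroxyl of 20 with 21 (hemiacetal carbon unassigned) | CC(C)[C@@H]([C@H](OC(O)/C=C/c1ccccc1)[C@H]1O[C@@]1(C)CCO[Si](C)(C)C(C)(C)C)C(=O)C/C(C)=C\I | intermediate (not isolated)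
23 | (1Z,4R,5R,6S,7R,8S)-10-[(tert-butyldimethylsilyl)oxy]-7,8-epoxy-4-hydroxy-1-iodo-2,8-dimethyl-5-(propan-2-yl)dec-1-en-6-yl (2E)-3-phenylprop-2-enoate | CC(C)[C@@H]([C@H](OC(=O)/C=C/c1ccccc1)[C@H]1O[C@@]1(C)CCO[Si](C)(C)C(C)(C)C)[C@@H](C/C(C)=C\I)O | intermediate
24 | (1Z,4R,5R,6S,7R,8S)-7,8-epoxy-4,10-dihydroxy-1-iodo-2,8-dimethyl-5-(propan-2-yl)dec-1-en-6-yl (2E)-3-phenylprop-2-enoate | CC(C)[C@@H]([C@H](OC(=O)/C=C/c1ccccc1)[C@H]1O[C@@]1(C)CCO)[C@@H](C/C(C)=C\I)O | intermediate
25 | (1Z,4R,5R,6S,7R,8S)-7,8-epoxy-4-hydroxy-1,10-diiodo-2,8-dimethyl-5-(propan-2-yl)dec-1-en-6-yl (2E)-3-phenylprop-2-enoate | CC(C)[C@@H]([C@H](OC(=O)/C=C/c1ccccc1)[C@H]1O[C@@]1(C)CCI)[C@@H](C/C(C)=C\I)O | intermediate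
26 | (1(10)Z,4S,5R,6S,7R,8R)-4,5-epoxy-8-hydroxygermacr-1(10)-en-6-yl (2E)-3-phenylprop-2-enoate | CC(C)[C@H]1[C@H](OC(=O)/C=C/c2ccccc2)[C@H]2O[C@@]2(C)CC/C=C(C)\C[C@H]1O | intermediate
27 | (1R,4S,5R,6S,7R,8R,10S)-1,10:4,5-diepoxy-8-hydroxygermacran-6-yl (2E)-3-phenylprop-2-enoate | CC(C)[C@H]1[C@H](OC(=O)/C=C/c2ccccc2)[C@H]2O[C@@]2(C)CC[C@H]2O[C@@]2(C)C[C@H]1O | target

Total step count: 17. Longest linear sequence: 14 steps (steps 1–4, then 8–17); the sulfone branch (steps 5–7) joins at step 10.

Steps most likely to fail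

Step 16 (Proposed new method). Ring closure may lose to intermolecular coupling (oligomerisation), to plain reduction of the C2–I bond, or to 1,5-hydrogen transfer from C6 to the C2 radical. The fallback joins the same two carbons by a polar sequence of known steps and sets out from 25. The C8 hydroxyl is silylated (Et3SiOTf, 2,6-lutidine, CH2Cl2, −78 °C) to the C8 triethylsilyl ether of 25, F1. Activated Zn dust in THF at 25–35 °C should insert only into the primary C–I bond and give the alkylzinc iodide F2. Slow addition of F2 to Pd2(dba)3/P(2-furyl)3 in THF/NMP at 50 °C closes the ring by intramolecular Negishi coupling (zerovalent palladium inserts into the alkenyl C–I bond, the zinc alkyl is transferred within the molecule) to the C8 triethylsilyl ether of the macrocycle, F3. HF·pyridine then removes the silyl group, and the route is rejoined at 26.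

Step 13. Hydride transfer from the hemiacetal of an α,β-unsaturated aldehyde may be outrun by samarium-mediated pinacol coupling or conjugate reduction of cinnamaldehyde, so that the ketone is not reduced or the cinnamoyl group is not delivered. The fallback sets out from 20 and runs the Evans–Tishchenko reduction with acetaldehyde, a standard partner, to give the C6 acetate C8 alcohol F4. Et3SiOTf/2,6-lutidine gives its C8 triethylsilyl ether F5. K2CO3 in MeOH at 0 °C removes the acetate and gives the C6 alcohol F6. Cinnamoyl chloride, Et3N and DMAP give the C6 cinnamate C8 silyl ether F7. HF·pyridine removes both silyl groups, and the route is rejoined at 24.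

Step 17. The ring conformation may override the directing effect of the C8 hydroxyl and give poor facial selectivity at C1=C10. The fallback sets out from 26 and replaces substrate control by reagent control: epoxidation with the dioxirane from the fructose-derived Shi ketone (enantiomer chosen to match the substrate), KHSO5 (as the triple salt 2KHSO5·KHSO4·K2SO4), K2CO3 buffer, MeCN/dimethoxymethane/H2O, 0 °C. This gives 27 directly, with no new compound.

Further compounds
F1 | step 16 | C8 triethylsilyl ether of 25 | CC(C)[C@@H]([C@H](OC(=O)/C=C/c1ccccc1)[C@H]1O[C@@]1(C)CCI)[C@@H](C/C(C)=C\I)O[Si](CC)(CC)CC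
F2 | step 16 | alkylzinc iodide from F1 (Zn at the former primary C–I carbon) | CC(C)[C@@H]([C@H](OC(=O)/C=C/c1ccccc1)[C@H]1O[C@@]1(C)CC[Zn]I)[C@@H](C/C(C)=C\I)O[Si](CC)(CC)CC
F3 | step 16 | C8 triethylsilyl ether of 26 | CC(C)[C@H]1[C@H](OC(=O)/C=C/c2ccccc2)[C@H]2O[C@@]2(C)CC/C=C(C)\C[C@H]1O[Si](CC)(CC)CC
F4 | step 13 | C6 acetate analogue of 23 (C8 hydroxyl free) | CC(C)[C@@H]([C@H](OC(C)=O)[C@H]1O[C@@]1(C)CCO[Si](C)(C)C(C)(C)C)[C@@H](C/C(C)=C\I)O
F5 | step 13 | C8 triethylsilyl ether of F4 | CC(C)[C@@H]([C@H](OC(C)=O)[C@H]1O[C@@]1(C)CCO[Si](C)(C)C(C)(C)C)[C@@H](C/C(C)=C\I)O[Si](CC)(CC)CC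
F6 | step 13 | C6 alcohol from F5 | CC(C)[C@@H]([C@H](O)[C@H]1O[C@@]1(C)CCO[Si](C)(C)C(C)(C)C)[C@@H](C/C(C)=C\I)O[Si](CC)(CC)CC
F7 | step 13 | C6 cinnamate of F6 (C8 triethylsilyl ether of 23) | CC(C)[C@@H]([C@H](OC(=O)/C=C/c1ccccc1)[C@H]1O[C@@]1(C)CCO[Si](C)(C)C(C)(C)C)[C@@H](C/C(C)=C\I)O[Si](CC)(CC)CC
F0 | step 17 | none | none
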